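The naphthazarin is cut through its substituted six-membered ring at C1–C8a and C4–C4a. The key step exploits that C1 and C4 sit on a symmetrical 5,8-dioxygenated benzo ring, while C2, which carries the C1′ stereocentre, and C3 correspond to C3 and C4 of a 3-substituted furan. One aryne–furan [4+2] cycloaddition therefore closes the carbocycle as an oxygen-bridged dihydronaphthalene with the complete side chain in place. Its partners are 3,6-dimethoxy-2-(trimethylsilyl)phenyl triflate and an (R)-3-furyl carbinol already acylated with 3-acetoxy-3-methylbutanoic acid; an ester is preferred to a silyl ether because the aryne is released by fluoride. Bridge opening, oxidation and demethylation complete the route.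

Key step: step 9

Remark: the target is a naphthazarin whose two ring tautomers interconvert rapidly, so the compound drawn with the side chain on the quinoid ring and the 6-substituted tautomer are one substance. 3-Acetoxy-3-methylbutanoic acid is made in one step from commercial 3-hydroxy-3-methylbutanoic acid and is not assumed to be purchasable.

Step 1
Reactants: 1 4-methylpent-3-enoic acid
Product: 3 N-methoxy-N,4-dimethylpent-3-enamide, via acyl imidazolide 2 (not isolated)
Conditions: 1,1'-carbonyldiimidazole, CH2Cl2, 0 °C to rt; then MeNH(OMe)·HCl, rt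
Reagents that add atoms: N,O-dimethylhydroxylamine hydrochloride, CNOC.Cl
Why: 1,1'-Carbonyldiimidazole coupling (acyl imidazolide formation, then aminolysis) is near-neutral, so the β,γ-double bond should stay out of conjugation while the Weinreb amide forms.

Step 2
Reactants: 4 3-bromofuran; 3 N-methoxy-N,4-dimethylpent-3-enamide
Product: 7 1-(furan-3-yl)-4-methylpent-3-en-1-one, via 3-furyllithium 5 (not isolated), via lithium hemiaminal chelate 6 (not isolated)
Conditions: 4, n-BuLi, THF, −78 °C; then 3, −78 °C; aq. NH4Cl at −78 °C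
Reagents that add atoms: none
Why: Bromine–lithium exchange at −78 °C gives 3-furyllithium before it can equilibrate to the 2-lithio isomer, and the Weinreb ketone synthesis stops at the ketone because chelate 6 only collapses on the cold quench, the addition of aryllithiums to this type of β,γ-unsaturated amide being established.

Step 3
Reactants: 7 1-(furan-3-yl)-4-methylpent-3-en-1-one
Product: 9 (1R)-1-(furan-3-yl)-4-methylpent-3-en-1-ol, via catechol borate ester 8 (not isolated)
Conditions: (S)-2-methyl-CBS-oxazaborolidine [(S)-1-methyl-3,3-diphenyltetrahydropyrrolo[1,2-c][1,3,2]oxazaborole] (10 mol %), catecholborane, toluene, −78 °C; then H2O, aq. NaOH wash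
Reagents that add atoms: none
Why: Corey–Bakshi–Shibata reduction: the oxazaborolidine binds the carbonyl oxygen with the planar 3-furyl group as the large substituent and delivers hydride to the Si face, as with aryl alkyl ketones, which sets C1′ as (R) under catalyst control, while catecholborane at −78 °C does not hydroborate the trisubstituted alkene.

Step 4
Reactants: 10 3-hydroxy-3-methylbutanoic acid
Product: 12 3-acetoxy-3-methylbutanoic acid, via mixed acetic anhydride 11 (not isolated)
Conditions: Ac2O, 4-(dimethylamino)pyridine (DMAP, cat.), pyridine, rt; then H2O, rt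
Reagents that add atoms: acetic anhydride, CC(=O)OC(C)=O
Why: Nucleophilic catalysis by DMAP (Steglich-type acylation) acetylates even the tertiary hydroxyl, and the mixed anhydride formed at the carboxyl group is far more labile to water than the tertiary acetate.

Step 5
Reactants: 9 (1R)-1-(furan-3-yl)-4-methylpent-3-en-1-ol; 12 3-acetoxy-3-methylbutanoic acid
Product: 13 (1R)-1-(furan-3-yl)-4-methylpent-3-en-1-yl 3-acetoxy-3-methylbutanoate
Conditions: N,N'-dicyclohexylcarbodiimide, DMAP (cat.), CH2Cl2, 0 °C to rt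
Reagents that add atoms: none
Why: Steglich esterification activates the acid, not the alcohol, so the C1′–O bond is never broken and the (R) configuration is carried over unchanged.

Step 6
Reactants: 14 2,5-dimethoxyphenol
Product: 15 2,5-dimethoxyphenyl N-(propan-2-yl)carbamate
Conditions: i-PrNCO, Et3N (cat.), CH2Cl2, rt
Reagents that add atoms: isopropyl isocyanate, CC(C)N=C=O
Why: Amine-catalysed carbamoylation of a phenol by an isocyanate is a simple addition that installs the strongest oxygen-based directing group for the next step.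

Step 7
Reactants: 15 2,5-dimethoxyphenyl N-(propan-2-yl)carbamate
Product: 19 3,6-dimethoxy-2-(trimethylsilyl)phenyl N-(propan-2-yl)carbamate, via N-silyl carbamate 16 (not isolated), via aryllithium 17 (not isolated), via bis-silyl carbamate 18 (not isolated)
Conditions: TBSOTf, TMEDA, Et2O, 0 °C to rt; then n-BuLi, TMEDA, −78 °C; then TMSCl, −78 °C to rt; aq. NaHSO4
Reagents that add atoms: chlorotrimethylsilane, C[Si](C)(C)Cl
Why: Directed ortho-metalation: once the N–H is masked in situ as the N-silyl derivative, the carbamate steers lithiation to C6, the only free ortho position and one also flanked by the C5 methoxy group, and the aryllithium is silylated by TMSCl before the acidic work-up removes the N-silyl group.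

Step 8
Reactants: 19 3,6-dimethoxy-2-(trimethylsilyl)phenyl N-(propan-2-yl)carbamate
Product: 21 3,6-dimethoxy-2-(trimethylsilyl)phenyl trifluoromethanesulfonate, via silylphenol 20 (not isolated)
Conditions: DBU, Et2NH, MeCN, 40 °C; then PhNTf2, rt
Reagents that add atoms: N-phenylbis(trifluoromethanesulfonimide), O=S(=O)(N(c1ccccc1)S(=O)(=O)C(F)(F)F)C(F)(F)F
Why: DBU induces E1cB fragmentation of the N-monoalkyl carbamate to the phenoxide and isopropyl isocyanate (scavenged by Et2NH), and the phenoxide is O-sulfonylated in the same flask by PhNTf2, a standard one-pot carbamate-to-triflate exchange.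

Step 9
Reactants: 13 (1R)-1-(furan-3-yl)-4-methylpent-3-en-1-yl 3-acetoxy-3-methylbutanoate; 21 3,6-dimethoxy-2-(trimethylsilyl)phenyl trifluoromethanesulfonate
Product: 23 (1R)-1-(5,8-dimethoxy-1,4-dihydro-1,4-epoxynaphthalen-2-yl)-4-methylpent-3-en-1-yl 3-acetoxy-3-methylbutanoate (both bridgehead epimers), via 3,6-dimethoxybenzyne 22 (not isolated)
Conditions: CsF, MeCN, rt; 21 (1.3 equiv) added slowly; purification on Et3N-deactivated silica
Reagents that add atoms: none
Why: Fluoride attacks the trimethylsilyl group of 21 and triflate leaves in a 1,2-elimination, and the strained 3,6-dimethoxybenzyne 22 is trapped by the furan diene in a concerted, suprafacial [4+2] cycloaddition, the well-known aryne–furan Diels–Alder reaction. The six-membered carbocycle is closed intermolecularly by annulation: C1–C8a and C4–C4a form together across furan C2 and C5, and the furan oxygen becomes the 1,4-epoxy bridge. The two bridgehead carbons are new stereocentres formed without control, giving both epimers relative to C1′, which is harmless because both are erased on aromatisation; C1′ itself is not touched. Because the aryne is twofold-symmetric no regiochemistry arises, and the 3-substituent of the furan necessarily ends on the alkene carbon that becomes quinone C2. The step needs chemoselectivity for the furan over the prenyl alkene (ene reaction) and over the ester groups; the far higher diene reactivity of furan, the low stationary aryne concentration from sparingly soluble CsF and the absence of any fluoride-labile or protic group in 13 should secure it.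

Step 10
Reactants: 23 (1R)-1-(5,8-dimethoxy-1,4-dihydro-1,4-epoxynaphthalen-2-yl)-4-methylpent-3-en-1-yl 3-acetoxy-3-methylbutanoate
Product: 27 (1R)-1-(5,8-dimethoxy-1,4-dioxo-1,4-dihydronaphthalen-2-yl)-4-methylpent-3-en-1-yl 3-acetoxy-3-methylbutanoate, via 2-substituted naphthol 24 (not isolated), via 3-substituted naphthol 25 (not isolated), via hydroquinone 26 (not isolated)
Conditions: TsOH·H2O (5 mol %), MeCN, 0 °C; then H2O, PhI(OAc)2 (2.2 equiv), 0 °C
Reagents that add atoms: water, O
Why: Acid-catalysed isomerisation of a 1,4-epoxy-1,4-dihydronaphthalene (bridgehead ionisation assisted by the methoxylated ring, 1,2-hydride shift, enolisation) gives naphthols 24 and 25, and hypervalent-iodine phenol oxidation with water as oxygen source takes both through hydroquinone 26 to the same para-quinone, so the direction of bridge opening is irrelevant.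

Step 11
Reactants: 27 (1R)-1-(5,8-dimethoxy-1,4-dioxo-1,4-dihydronaphthalen-2-yl)-4-methylpent-3-en-1-yl 3-acetoxy-3-methylbutanoate
Product: 29 (1R)-1-(5,8-dihydroxy-1,4-dioxo-1,4-dihydronaphthalen-2-yl)-4-methylpent-3-en-1-yl 3-acetoxy-3-methylbutanoate, via naphthodiquinone 28 (not isolated)
Conditions: AgO, aq. HNO3 (6 mol/L), 1,4-dioxane, rt, minutes; extraction into CHCl3; then aq. Na2S2O4 (about 1 equiv), rt
Reagents that add atoms: water, O
Why: Oxidative demethylation of the para-dimethoxyarene ring by AgO in nitric acid gives naphthodiquinone 28, whose mild two-electron reduction by dithionite stops at the naphthazarin, the established way from 5,8-dimethoxy- to 5,8-dihydroxy-1,4-naphthoquinones including ones with a 1′-acyloxy side chain; C1′ takes no part.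

Compound list
1 | 4-methylpent-3-enoic acid | CC(C)=CCC(=O)O | starting material
2 | 1-(4-methylpent-3-enoyl)-1H-imidazole | CC(C)=CCC(=O)n1ccnc1 | intermediate (not isolated)
3 | N-methoxy-N,4-dimethylpent-3-enamide | CC(C)=CCC(=O)N(C)OC | intermediate
4 | 3-bromofuran | Brc1ccoc1 | starting material
5 | 3-furyllithium | [Li]c1ccoc1 | intermediate (not isolated)
6 | lithium 1-(furan-3-yl)-1-[methoxy(methyl)amino]-4-methylpent-3-en-1-olate | CC(C)=CCC(O[Li])(N(C)OC)c1ccoc1 | intermediate (not isolated)
7 | 1-(furan-3-yl)-4-methylpent-3-en-1-one | CC(C)=CCC(=O)c1ccoc1 | intermediate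
8 | 2-{[(1R)-1-(furan-3-yl)-4-methylpent-3-en-1-yl]oxy}-1,3,2-benzodioxaborole | CC(C)=CC[C@@H](OB1Oc2ccccc2O1)c1ccoc1 | intermediate (not isolated)
9 | (1R)-1-(furan-3-yl)-4-methylpent-3-en-1-ol | CC(C)=CC[C@@H](O)c1ccoc1 | intermediate
10 | 3-hydroxy-3-methylbutanoic acid | CC(C)(O)CC(=O)O | starting material
11 | acetic 3-acetoxy-3-methylbutanoic anhydride | CC(=O)OC(C)(C)CC(=O)OC(C)=O | intermediate (not isolated)
12 | 3-acetoxy-3-methylbutanoic acid | CC(=O)OC(C)(C)CC(=O)O | intermediate
13 | (1R)-1-(furan-3-yl)-4-methylpent-3-en-1-yl 3-acetoxy-3-methylbutanoate | CC(=O)OC(C)(C)CC(=O)O[C@H](CC=C(C)C)c1ccoc1 | intermediate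
14 | 2,5-dimethoxyphenol | COc1ccc(OC)c(O)c1 | starting material
15 | 2,5-dimethoxyphenyl N-(propan-2-yl)carbamate | COc1ccc(OC)c(OC(=O)NC(C)C)c1 | intermediate
16 | 2,5-dimethoxyphenyl N-(tert-butyldimethylsilyl)-N-(propan-2-yl)carbamate | COc1ccc(OC)c(OC(=O)N(C(C)C)[Si](C)(C)C(C)(C)C)c1 | intermediate (not isolated)
17 | [2-({[tert-butyl(dimethyl)silyl](propan-2-yl)carbamoyl}oxy)-3,6-dimethoxyphenyl]lithium | COc1ccc(OC)c(OC(=O)N(C(C)C)[Si](C)(C)C(C)(C)C)c1[Li] | intermediate (not isolated)
18 | 3,6-dimethoxy-2-(trimethylsilyl)phenyl N-(tert-butyldimethylsilyl)-N-(propan-2-yl)carbamate | COc1ccc(OC)c(OC(=O)N(C(C)C)[Si](C)(C)C(C)(C)C)c1[Si](C)(C)C | intermediate (not isolated)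
19 | 3,6-dimethoxy-2-(trimethylsilyl)phenyl N-(propan-2-yl)carbamate | COc1ccc(OC)c(OC(=O)NC(C)C)c1[Si](C)(C)C | intermediate
20 | 3,6-dimethoxy-2-(trimethylsilyl)phenol | COc1ccc(OC)c(O)c1[Si](C)(C)C | intermediate (not isolated)
21 | 3,6-dimethoxy-2-(trimethylsilyl)phenyl trifluoromethanesulfonate | COc1ccc(OC)c(OS(=O)(=O)C(F)(F)F)c1[Si](C)(C)C | intermediate
22 | 3,6-dimethoxybenzyne | COC1=CC=C(OC)C#C1 | intermediate (not isolated)
23 | (1R)-1-(5,8-dimethoxy-1,4-dihydro-1,4-epoxynaphthalen-2-yl)-4-methylpent-3-en-1-yl 3-acetoxy-3-methylbutanoate, both bridgehead epimers | CC(=O)OC(C)(C)CC(=O)O[C@H](CC=C(C)C)C1=CC2OC1c1c(OC)ccc(OC)c12 | intermediate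
24 | (1R)-1-(1-hydroxy-5,8-dimethoxynaphthalen-2-yl)-4-methylpent-3-en-1-yl 3-acetoxy-3-methylbutanoate | CC(=O)OC(C)(C)CC(=O)O[C@H](CC=C(C)C)c1ccc2c(OC)ccc(OC)c2c1O | intermediate (not isolated)
25 | (1R)-1-(4-hydroxy-5,8-dimethoxynaphthalen-2-yl)-4-methylpent-3-en-1-yl 3-acetoxy-3-methylbutanoate | CC(=O)OC(C)(C)CC(=O)O[C@H](CC=C(C)C)c1cc(O)c2c(OC)ccc(OC)c2c1 | intermediate (not isolated)
26 | (1R)-1-(1,4-dihydroxy-5,8-dimethoxynaphthalen-2-yl)-4-methylpent-3-en-1-yl 3-acetoxy-3-methylbutanoate | CC(=O)OC(C)(C)CC(=O)O[C@H](CC=C(C)C)c1cc(O)c2c(OC)ccc(OC)c2c1O | intermediate (not isolated)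
27 | (1R)-1-(5,8-dimethoxy-1,4-dioxo-1,4-dihydronaphthalen-2-yl)-4-methylpent-3-en-1-yl 3-acetoxy-3-methylbutanoate | CC(=O)OC(C)(C)CC(=O)O[C@H](CC=C(C)C)C1=CC(=O)c2c(OC)ccc(OC)c2C1=O | intermediate
28 | (1R)-4-methyl-1-(1,4,5,8-tetraoxo-1,4,5,8-tetrahydronaphthalen-2-yl)pent-3-en-1-yl 3-acetoxy-3-methylbutanoate | CC(=O)OC(C)(C)CC(=O)O[C@H](CC=C(C)C)C1=CC(=O)C2=C(C1=O)C(=O)C=CC2=O | intermediate (not isolated)
29 | (1R)-1-(5,8-dihydroxy-1,4-dioxo-1,4-dihydronaphthalen-2-yl)-4-methylpent-3-en-1-yl 3-acetoxy-3-methylbutanoate | CC(=O)OC(C)(C)CC(=O)O[C@H](CC=C(C)C)C1=CC(=O)c2c(O)ccc(O)c2C1=O | target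

Total step count: 11. Longest linear sequence: 7 steps (steps 1, 2, 3, 5, 9, 10, 11).

Steps most likely to fail

Step 9. The aryne may be consumed by pathways other than cycloaddition (ene reaction at the prenyl alkene, self-condensation), and fluoride may induce β-elimination of acetate from the ester while the aryne is released slowly. The fallback keeps the ester out of the fluoride step and attaches it after the cycloaddition. It sets out from alcohol 9. Silylation (TBSCl, imidazole, DMF) gives (R)-tert-butyl{[1-(furan-3-yl)-4-methylpent-3-en-1-yl]oxy}dimethylsilane F1. Cycloaddition with 21 under the conditions of step 9 gives 2-[(1R)-1-(tert-butyldimethylsilyloxy)-4-methylpent-3-en-1-yl]-5,8-dimethoxy-1,4-dihydro-1,4-epoxynaphthalene F2. Bu4NF in THF at 0 °C, to which the base-stable oxabicycle is inert, frees (1R)-1-(5,8-dimethoxy-1,4-dihydro-1,4-epoxynaphthalen-2-yl)-4-methylpent-3-en-1-ol F3. Esterification with 12 as in step 5 comes back to the route at 23.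

Step 10. While the electron-rich naphthols are present, the C1′ acyloxy group may ionise or leave through an ortho-quinone methide, with loss or racemisation of the stereocentre, and the acid may attack the prenyl alkene. The fallback carries a silyloxy group, a far poorer leaving group, through aromatisation and oxidation and introduces the ester at the quinone stage. It sets out from alcohol 9 and passes through F1 and F2, made as in the fallback for step 9. The conditions of step 10 should open F2 to 2-[(1R)-1-(tert-butyldimethylsilyloxy)-4-methylpent-3-en-1-yl]-5,8-dimethoxynaphthalen-1-ol F4 and 3-[(1R)-1-(tert-butyldimethylsilyloxy)-4-methylpent-3-en-1-yl]-5,8-dimethoxynaphthalen-1-ol F5. Both are oxidised through 2-[(1R)-1-(tert-butyldimethylsilyloxy)-4-methylpent-3-en-1-yl]-5,8-dimethoxynaphthalene-1,4-diol F6 to 2-[(1R)-1-(tert-butyldimethylsilyloxy)-4-methylpent-3-en-1-yl]-5,8-dimethoxynaphthalene-1,4-dione F7. HF·pyridine in THF–pyridine at 0 °C gives 2-[(1R)-1-hydroxy-4-methylpent-3-en-1-yl]-5,8-dimethoxynaphthalene-1,4-dione F8. Esterification with 12 as in step 5 comes back to the route at 27.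

Step 11. The side chain may be over-oxidised or damaged by acid in the AgO/nitric acid medium, and the C1′ carboxylate may be expelled reductively if the diquinone is over-reduced. The fallback avoids both the diquinone and the strongly acidic oxidant. It sets out from quinone 27. Reductive acetylation (Zn, Ac2O, NaOAc, rt) gives (1R)-1-(1,4-diacetoxy-5,8-dimethoxynaphthalen-2-yl)-4-methylpent-3-en-1-yl 3-acetoxy-3-methylbutanoate F9. Its dimethoxy ring is no longer deactivated by a fused quinone, so (NH4)2Ce(NO3)6 in MeCN–H2O at 0 °C should oxidise it to (1R)-1-(1,4-diacetoxy-5,8-dioxo-5,8-dihydronaphthalen-2-yl)-4-methylpent-3-en-1-yl 3-acetoxy-3-methylbutanoate F10. Brief methanolysis (K2CO3 cat., MeOH, 0 °C) should remove the two activated aryl acetates in preference to the alkyl esters. This comes back to the route at 29, since the two naphthazarin tautomers are one compound.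

Further compounds
F1 | step 9 | (R)-tert-butyl{[1-(furan-3-yl)-4-methylpent-3-en-1-yl]oxy}dimethylsilane | CC(C)=CC[C@@H](O[Si](C)(C)C(C)(C)C)c1ccoc1
F2 | step 9 | 2-[(1R)-1-(tert-butyldimethylsilyloxy)-4-methylpent-3-en-1-yl]-5,8-dimethoxy-1,4-dihydro-1,4-epoxynaphthalene, both bridgehead epimers | CC(C)=CC[C@@H](O[Si](C)(C)C(C)(C)C)C1=CC2OC1c1c(OC)ccc(OC)c12
F3 | step 9 | (1R)-1-(5,8-dimethoxy-1,4-dihydro-1,4-epoxynaphthalen-2-yl)-4-methylpent-3-en-1-ol, both bridgehead epimers | CC(C)=CC[C@@H](O)C1=CC2OC1c1c(OC)ccc(OC)c12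
F4 | step 10 | 2-[(1R)-1-(tert-butyldimethylsilyloxy)-4-methylpent-3-en-1-yl]-5,8-dimethoxynaphthalen-1-ol | CC(C)=CC[C@@H](O[Si](C)(C)C(C)(C)C)c1ccc2c(OC)ccc(OC)c2c1O
F5 | step 10 | 3-[(1R)-1-(tert-butyldimethylsilyloxy)-4-methylpent-3-en-1-yl]-5,8-dimethoxynaphthalen-1-ol | CC(C)=CC[C@@H](O[Si](C)(C)C(C)(C)C)c1cc(O)c2c(OC)ccc(OC)c2c1
F6 | step 10 | 2-[(1R)-1-(tert-butyldimethylsilyloxy)-4-methylpent-3-en-1-yl]-5,8-dimethoxynaphthalene-1,4-diol | CC(C)=CC[C@@H](O[Si](C)(C)C(C)(C)C)c1cc(O)c2c(OC)ccc(OC)c2c1O
F7 | step 10 | 2-[(1R)-1-(tert-butyldimethylsilyloxy)-4-methylpent-3-en-1-yl]-5,8-dimethoxynaphthalene-1,4-dione | CC(C)=CC[C@@H](O[Si](C)(C)C(C)(C)C)C1=CC(=O)c2c(OC)ccc(OC)c2C1=O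
F8 | step 10 | 2-[(1R)-1-hydroxy-4-methylpent-3-en-1-yl]-5,8-dimethoxynaphthalene-1,4-dione | CC(C)=CC[C@@H](O)C1=CC(=O)c2c(OC)ccc(OC)c2C1=O
F9 | step 11 | (1R)-1-(1,4-diacetoxy-5,8-dimethoxynaphthalen-2-yl)-4-methylpent-3-en-1-yl 3-acetoxy-3-methylbutanoate | CC(=O)OC(C)(C)CC(=O)O[C@H](CC=C(C)C)c1cc(OC(C)=O)c2c(OC)ccc(OC)c2c1OC(C)=O
F10 | step 11 | (1R)-1-(1,4-diacetoxy-5,8-dioxo-5,8-dihydronaphthalen-2-yl)-4-methylpent-3-en-1-yl 3-acetoxy-3-methylbutanoate | CC(=O)OC(C)(C)CC(=O)O[C@H](CC=C(C)C)c1cc(OC(C)=O)c2C(=O)C=CC(=O)c2c1OC(C)=O
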